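**Retrosynthetic overview**
- Target ⇐ its 3,4-O-isopropylidene acetal (acid hydrolysis) ⇐ all-cis 5,6-diol (site-selective benzoylation of the equatorial O5).
- All-cis diol ⇐ tertiary α-hydroxy aldehyde on a cyclopentene, by a chelate-controlled α-ketol 1,2-shift (formyl carbon becomes C6) and in-flask reduction of the ring ketone (C5). This is the only ring construction: the six-membered ring is made by expanding the purchased five-membered ring.
- α-Hydroxy aldehyde ⇐ dithiane carbinol (formyl anion added to the ketone anti to the acetonide, primary OH benzoylated) ⇐ hydroxymethyl enone.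
- Hydroxymethyl enone ⇐ (4S,5S)-4,5-O-isopropylidene-cyclopent-2-enone + formaldehyde (Morita–Baylis–Hillman). The enone supplies C3 and C4, the shift sets C6, the reduction sets C5.

Assumption: enone 1 is bought as the (3aS,6aS) antipode (the enantiomer of the D-ribose-derived acetonide enone); both antipodes are catalogue compounds.
Numbering used for the six-membered ring: C1 carries CH2OBz, C1=C2, C3–C6 carry oxygen; in the target all four ring oxygens are cis (3S,4S,5R,6R).

Step 1
Reactants: 1 (3aS,6aS)-2,2-dimethyl-3a,6a-dihydro-4H-cyclopenta[d][1,3]dioxol-4-one; 2 formaldehyde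
Product: 3 (3aS,6aS)-5-(hydroxymethyl)-2,2-dimethyl-3a,6a-dihydro-4H-cyclopenta[d][1,3]dioxol-4-one
Conditions: 37% aq. HCHO (3 equiv), imidazole (1 equiv), THF/H2O 1:1, 23 °C, 36 h
Reagents that add atoms: none
Why: Morita–Baylis–Hillman reaction (imidazole adds reversibly to the β-carbon, the enolate is hydroxymethylated at the α-carbon, the catalyst is expelled); no stereocentre is formed and the cis-fused acetonide centres cannot epimerise.

Step 2
Reactants: 3 (3aS,6aS)-5-(hydroxymethyl)-2,2-dimethyl-3a,6a-dihydro-4H-cyclopenta[d][1,3]dioxol-4-one; 4 1,3-dithiane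
Product: 6 (3aS,4R,6aS)-4-(1,3-dithian-2-yl)-5-(hydroxymethyl)-2,2-dimethyl-3a,6a-dihydro-4H-cyclopenta[d][1,3]dioxol-4-ol, via 2-lithio-1,3-dithiane 5 (not isolated)
Conditions: 4 (2.3 equiv), n-BuLi (2.2 equiv), THF, −30 °C, 2 h; then 3, −78 °C, 1 h; aq. NH4Cl
Reagents that add atoms: none
Why: Corey–Seebach 1,2-addition of a formyl anion equivalent to the ketone; the first equivalent makes the primary hydroxyl a non-leaving alkoxide, and the nucleophile enters the convex face anti to the dioxolane, so the new tertiary hydroxyl is cis to the acetonide oxygens (4R).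

Step 3
Reactants: 6 (3aS,4R,6aS)-4-(1,3-dithian-2-yl)-5-(hydroxymethyl)-2,2-dimethyl-3a,6a-dihydro-4H-cyclopenta[d][1,3]dioxol-4-ol
Product: 7 [(3aS,4R,6aS)-4-(1,3-dithian-2-yl)-4-hydroxy-2,2-dimethyl-3a,6a-dihydro-4H-cyclopenta[d][1,3]dioxol-5-yl]methyl benzoate
Conditions: BzCl (1.1 equiv), pyridine, CH2Cl2, 0 °C
Reagents that add atoms: benzoyl chloride, O=C(Cl)c1ccccc1
Why: Selective O-acylation of the primary allylic alcohol (the tertiary carbinol is inert); the ester also prevents lactol formation once the aldehyde is unmasked.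

Step 4
Reactants: 7 [(3aS,4R,6aS)-4-(1,3-dithian-2-yl)-4-hydroxy-2,2-dimethyl-3a,6a-dihydro-4H-cyclopenta[d][1,3]dioxol-5-yl]methyl benzoate
Product: 8 [(3aS,4R,6aS)-4-formyl-4-hydroxy-2,2-dimethyl-3a,6a-dihydro-4H-cyclopenta[d][1,3]dioxol-5-yl]methyl benzoate
Conditions: PhI(OCOCF3)2 (1.5 equiv), NaHCO3, MeCN/H2O 9:1, 0 °C, 10 min; used crude
Reagents that add atoms: water, O
Why: Oxidative dethioacetalisation with a hypervalent iodine reagent in buffered aqueous acetonitrile frees the aldehyde under conditions that spare alkene, acetonide and benzoate, and the buffer prevents a premature, unchelated acid-induced shift.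

Step 5
Reactants: 8 [(3aS,4R,6aS)-4-formyl-4-hydroxy-2,2-dimethyl-3a,6a-dihydro-4H-cyclopenta[d][1,3]dioxol-5-yl]methyl benzoate
Product: 10 [(3S,4R,5R,6R)-5,6-dihydroxy-3,4-(isopropylidenedioxy)cyclohex-1-en-1-yl]methyl benzoate, via ring-expanded ketol 9 (not isolated)
Conditions: Me2AlCl (1.05 equiv), CH2Cl2, −78 → −20 °C; then NaBH4, EtOH, −78 °C; aq. potassium sodium tartrate
Reagents that add atoms: none
Why: Proposed new method: Me2AlCl turns the tertiary hydroxyl into a chloro(methyl)aluminium alkoxide whose metal also binds the formyl oxygen, so that C–O and C=O are held syn-periplanar in a five-membered chelate and the alkenyl ring carbon (the better σ-donor; the other ring carbon is deactivated by its acetal oxygen) makes the 1,2-shift onto the activated formyl carbon (α-ketol rearrangement, cyclopentene to cyclohexene ring expansion), which with the formyl group anti to the dioxolane puts the new C6 hydroxyl on the acetonide face (6R), after which borohydride reduces the still chelated ketone from the open face anti to both flanking C–O bonds to set C5 (5R, all-cis); the closest known reaction type is the Lewis-acid-promoted α-ketol ring expansion of 1-hydroxycycloalkanecarbaldehydes (and the aluminium alkoxide D-homoannulation of 17-hydroxy-20-oxo steroids), which has not been shown on a 1-hydroxycyclopent-2-ene-1-carbaldehyde with competing alkenyl and α-alkoxyalkyl migrating groups nor coupled in one flask to chelate-directed reduction.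

Step 6
Reactants: 10 [(3S,4R,5R,6R)-5,6-dihydroxy-3,4-(isopropylidenedioxy)cyclohex-1-en-1-yl]methyl benzoate
Product: 11 [(3S,4S,5R,6R)-5-(benzoyloxy)-6-hydroxy-3,4-(isopropylidenedioxy)cyclohex-1-en-1-yl]methyl benzoate
Conditions: BzCl (1.05 equiv), Me2SnCl2 (5 mol %), i-Pr2NEt, THF, 0 °C
Reagents that add atoms: benzoyl chloride, O=C(Cl)c1ccccc1
Why: Organotin-catalysed site-selective monoacylation of a cis-1,2-diol, which acylates the equatorial oxygen: O5 is equatorial, whereas O6 is pseudo-axial (held so by allylic 1,2-strain with the CH2OBz arm) and more hindered; no stereocentre is touched.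

Step 7
Reactants: 11 [(3S,4S,5R,6R)-5-(benzoyloxy)-6-hydroxy-3,4-(isopropylidenedioxy)cyclohex-1-en-1-yl]methyl benzoate
Product: 12 [(3S,4S,5R,6R)-5-(benzoyloxy)-3,4,6-trihydroxycyclohex-1-en-1-yl]methyl benzoate
Conditions: TFA/H2O 9:1, CH2Cl2, 0 °C, 20 min
Reagents that add atoms: none
Why: Acid hydrolysis of the isopropylidene acetal; both benzoates are stable to acid, and acidic rather than basic conditions avoid benzoyl migration among the cis hydroxyls.

**Compound list**
1 | (3aS,6aS)-2,2-dimethyl-3a,6a-dihydro-4H-cyclopenta[d][1,3]dioxol-4-one | O=C1C=C[C@@H]2OC(C)(C)O[C@H]12 | starting material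
2 | formaldehyde | C=O | starting material
3 | (3aS,6aS)-5-(hydroxymethyl)-2,2-dimethyl-3a,6a-dihydro-4H-cyclopenta[d][1,3]dioxol-4-one | O=C1C(CO)=C[C@@H]2OC(C)(C)O[C@H]12 | intermediate
4 | 1,3-dithiane | C1CSCSC1 | starting material
5 | 2-lithio-1,3-dithiane | [Li]C1SCCCS1 | intermediate
6 | (3aS,4R,6aS)-4-(1,3-dithian-2-yl)-5-(hydroxymethyl)-2,2-dimethyl-3a,6a-dihydro-4H-cyclopenta[d][1,3]dioxol-4-ol | O[C@]1(C3SCCCS3)C(CO)=C[C@@H]2OC(C)(C)O[C@H]12 | intermediate
7 | [(3aS,4R,6aS)-4-(1,3-dithian-2-yl)-4-hydroxy-2,2-dimethyl-3a,6a-dihydro-4H-cyclopenta[d][1,3]dioxol-5-yl]methyl benzoate | O[C@]1(C3SCCCS3)C(COC(=O)c4ccccc4)=C[C@@H]2OC(C)(C)O[C@H]12 | intermediate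
8 | [(3aS,4R,6aS)-4-formyl-4-hydroxy-2,2-dimethyl-3a,6a-dihydro-4H-cyclopenta[d][1,3]dioxol-5-yl]methyl benzoate | O[C@]1(C=O)C(COC(=O)c3ccccc3)=C[C@@H]2OC(C)(C)O[C@H]12 | intermediate
9 | [(3S,4S,6R)-6-hydroxy-3,4-(isopropylidenedioxy)-5-oxocyclohex-1-en-1-yl]methyl benzoate | O=C(OCC1=C[C@@H]2OC(C)(C)O[C@@H]2C(=O)[C@@H]1O)c1ccccc1 | intermediate
10 | [(3S,4R,5R,6R)-5,6-dihydroxy-3,4-(isopropylidenedioxy)cyclohex-1-en-1-yl]methyl benzoate | O=C(OCC1=C[C@@H]2OC(C)(C)O[C@@H]2[C@H](O)[C@@H]1O)c1ccccc1 | intermediate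
11 | [(3S,4S,5R,6R)-5-(benzoyloxy)-6-hydroxy-3,4-(isopropylidenedioxy)cyclohex-1-en-1-yl]methyl benzoate | O=C(OCC1=C[C@@H]2OC(C)(C)O[C@@H]2[C@H](OC(=O)c3ccccc3)[C@@H]1O)c1ccccc1 | intermediate
12 | [(3S,4S,5R,6R)-5-(benzoyloxy)-3,4,6-trihydroxycyclohex-1-en-1-yl]methyl benzoate | O=C(OCC1=C[C@H](O)[C@H](O)[C@H](OC(=O)c2ccccc2)[C@@H]1O)c1ccccc1 | target

**Step count and risks**
Total steps: 7. Longest linear sequence: 7 steps (1 → 12).

Most likely to fail, first: step 5, the new chelate-controlled ring expansion with in-flask reduction. A shift of the acetal-bearing carbon instead of the alkenyl carbon is not the exposure, because that regioisomeric ketol is reduced to the same diol 10. The exposures are epimerisation of the doubly activated C6 centre, methyl transfer from aluminium to the aldehyde, and an unchelated shift giving the C6 epimer. The fallback uses a documented, different one-carbon ring expansion; it sets out from 3 and comes back at 10. (4-Methoxybenzyloxy)methyl phenyl sulfide is lithiated (s-BuLi, THF, −78 °C) and added (2.2 equiv) to 3 to give the adduct diol F1. BzCl/pyridine gives its primary benzoate F2. CuOTf (monovalent copper) removes the thiolate, and the resulting oxocarbenium ion triggers the known semipinacol shift to the ring-expanded α-(4-methoxybenzyloxy) ketone F3. NaBH4 gives the alcohol F4 (the all-cis isomer is separated from any C6 epimer), and DDQ in wet CH2Cl2 frees O6 to deliver 10.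

Second: step 6, the site-selective benzoylation of O5 over O6, which rests on a conformational preference. The fallback replaces selectivity by protection; it sets out from 8 and comes back at 12. The Me2AlCl shift is run without borohydride and ketol 9 is isolated. TESOTf/2,6-lutidine gives the C6 triethylsilyl ether of the ketol F5. NaBH4 (MeOH, −40 °C) reduces C5 anti to both flanking oxygens to the O6-silylated alcohol F6, whose only free hydroxyl is O5. BzCl/DMAP gives the O6-silylated dibenzoate F7, and TFA/H2O removes the silyl ether and the acetonide together to give 12.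

Third: step 4, unmasking the dithiane to a tertiary α-hydroxy aldehyde that is prone to uncontrolled shift or over-oxidation. The fallback uses a vinyl group as the formyl equivalent; it sets out from 3 and comes back at 8. CH2=CHMgBr/CeCl3 (THF, −78 °C) adds to the ketone anti to the acetonide to give the vinyl carbinol diol F8. BzCl/pyridine gives its primary benzoate F9. OsO4 (2 mol %)/NaIO4/2,6-lutidine in dioxane–water cleaves only the unhindered monosubstituted vinyl group (the ring alkene is trisubstituted and deactivated by three allylic oxygens) to give 8.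

Further compounds
F1 | step 5 | adduct diol of 3 with [(4-methoxybenzyloxy)(phenylthio)methyl]lithium (tertiary OH cis to the acetonide) | O[C@]1(C(Sc3ccccc3)OCc4ccc(OC)cc4)C(CO)=C[C@@H]2OC(C)(C)O[C@H]12
F2 | step 5 | primary benzoate of F1 | O[C@]1(C(Sc3ccccc3)OCc4ccc(OC)cc4)C(COC(=O)c5ccccc5)=C[C@@H]2OC(C)(C)O[C@H]12
F3 | step 5 | [(3S,4S)-3,4-(isopropylidenedioxy)-6-(4-methoxybenzyloxy)-5-oxocyclohex-1-en-1-yl]methyl benzoate (C6 epimers) | O=C(OCC1=C[C@@H]2OC(C)(C)O[C@@H]2C(=O)C1OCc3ccc(OC)cc3)c4ccccc4
F4 | step 5 | O6-(4-methoxybenzyl) ether of 10 (all-cis) | O=C(OCC1=C[C@@H]2OC(C)(C)O[C@@H]2[C@H](O)[C@@H]1OCc3ccc(OC)cc3)c4ccccc4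
F5 | step 6 | O6-triethylsilyl ether of ketol 9 | O=C(OCC1=C[C@@H]2OC(C)(C)O[C@@H]2C(=O)[C@@H]1O[Si](CC)(CC)CC)c3ccccc3
F6 | step 6 | O6-triethylsilyl ether of 10 (free O5 hydroxyl, all-cis) | O=C(OCC1=C[C@@H]2OC(C)(C)O[C@@H]2[C@H](O)[C@@H]1O[Si](CC)(CC)CC)c3ccccc3
F7 | step 6 | O6-triethylsilyl ether of 11 | O=C(OCC1=C[C@@H]2OC(C)(C)O[C@@H]2[C@H](OC(=O)c3ccccc3)[C@@H]1O[Si](CC)(CC)CC)c4ccccc4
F8 | step 4 | (3aS,6aS)-4-ethenyl-5-(hydroxymethyl)-2,2-dimethyl-3a,6a-dihydro-4H-cyclopenta[d][1,3]dioxol-4-ol (OH cis to the acetonide) | O[C@]1(C=C)C(CO)=C[C@@H]2OC(C)(C)O[C@H]12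
F9 | step 4 | primary benzoate of F8 | O[C@]1(C=C)C(COC(=O)c3ccccc3)=C[C@@H]2OC(C)(C)O[C@H]12
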